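All constants belong to no real substance; the flask was simulated.

Slowness is the first worry in this flask: will the catalyst's round get through the charge within the time, or be caught short?

substrate 0.028 M; coupling partner 0.0168 M (fed, over 2.0 min); free catalyst 22 µM; time 2.0 h

    substrate + free catalyst ⇌ catalyst intermediate A (K1 = 77 M⁻¹, k1 = 340 M⁻¹ s⁻¹)
    coupling partner + catalyst intermediate A → catalyst intermediate B (k2 = 12000 M⁻¹ s⁻¹)
    catalyst intermediate B ⇌ released group + catalyst intermediate C (K3 = 0.029 M, k3 = 2.2 s⁻¹)
    catalyst intermediate C → free catalyst + product (k4 = 2.2 s⁻¹)
    2 free catalyst → spent catalyst (k5 = 41 M⁻¹ s⁻¹)
    released group → by-product carried off (k6 = 0.0014 s⁻¹)

1. which holds at 2.0 h: what has brought the reaction to rest, or that it has not come to rest (all of the substrate has reacted / the coupling partner has run out first / no working catalyst is left / forward and back rates have come level / it is still moving)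
2. conversion of substrate at 2.0 h
3. amount of product at 2.0 h, in percent of the substrate charged

- a doubled species enters its step squared and goes two at a time
- the reaction counts as stopped when no species that holds the substrate changes by six tenths of a point or more over the second half of the time
- run time (flask): 2.0 h

**Catalyst pace.** Start with time constants. At the charged substrate, free catalyst binds in about 0.105 s, which is shorter than the 0.909 s you get by adding the forward times of the two steps after coupling. So, as a rough estimate, count binding as quick and take those two steps as the length of a round. If you ignore catalyst loss and the way back from released group, the catalyst charge gets through the coupling partner in about 0.193 h, which is shorter than the run time. By hand, then, the catalyst charge changes the pace of this flask, and the estimate gives no shortage of time.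

**Partner charge.** Each turn uses one substrate and one coupling partner and gives one product. The quantity to carry is therefore 0.600, the partner ceiling: coupling partner charged per substrate charged, held at one at most. By hand, it rises and falls in step with the partner charge while that charge stays below the substrate charge. In this flask the coupling partner is the limiting reagent, since less of it is charged than of substrate.

**Substrate charge.** In this flask, more substrate lowers the ceiling as a fraction, and less raises it, up to one.

**Feed time.** The feed of 2.0 min is shorter than the drain time, and it does not enter the ceiling.

**My reckoning.** I commit to the coupling partner has run out first, a conversion of 60.0%, and the same amount of product.

**The forecast.** It gives the coupling partner has run out first, conversion 60% and product 60%, reasoning that “The partner is charged at only 0.6 equivalents and each turnover uses one”.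

**The flask.** At 2.0 h the outcome is the coupling partner has run out first, with conversion 60.0% and product 60.0%. Of the charges, 0% of the coupling partner remains, less than the 40% of the substrate. Waiting brings nothing: at 20.0 h conversion reads 60.0%. Moved singly by one same factor, the settings rank coupling partner (18 points), then substrate (18 points), then free catalyst (under 0.05 points), and the gradual adding of the coupling partner makes no difference to conversion.

**Neighbouring flask.** The flask stands at its ceiling of 0.600. Now take the neighbour flask, charged with 0.010 M of coupling partner and otherwise the same. Its ceiling comes to 0.357. That neighbour flask gives conversion 35.7% and product 35.7%, and it ends with 0% of its coupling partner and 64% of its substrate left.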